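**Assumptions**
- The exocyclic alkene is Z (aryl cis to the ring oxygen) and the carbinol is (S), both read from the SMILES.
- 3,4-Dibromo-2(5H)-furanone (from furfural via mucobromic acid) and the three aryl building blocks are commercial.
- Both chiral-ligand enantiomers are available, so the one giving (S) is chosen by a quick screen.

**Retrosynthesis**
1. The carbinol C–C bond is made last, in a catalytic asymmetric Nozaki–Hiyama–Kishi (NHK) coupling of a 3-bromo-4-aryl-5-arylidene butenolide with the mirror-symmetric 3,5-dibromo-4-methoxybenzaldehyde. The chiral Cr catalyst differentiates the aldehyde's enantiotopic faces, which breaks the symmetry and sets the only stereocentre.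
2. The Z-5-arylidene comes from an aldol–dehydration of a 3-bromo-4-aryl butenolide with a protected 3-bromo-4-hydroxybenzaldehyde.
3. The 4-aryl group comes from a regioselective Suzuki coupling at C4 of 3,4-dibromo-2(5H)-furanone.
4. No ring is built in the route. The butenolide is a furan-derived starting material, and the arenes come from halophenol and hydroxybenzaldehyde feedstocks.

**Route**

**Step 1**
Reactants: 1 (2-bromo-4-iodophenol)
Product: 2 (tert-butyl(2-bromo-4-iodophenoxy)dimethylsilane)
Conditions: TBSCl, imidazole, DMF, 0 °C → rt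
Reagents that add atoms: TBSCl, CC(C)(C)[Si](C)(C)Cl
Why: Standard silylation masks the phenol so it survives the later Suzuki, aldol and NHK steps.

**Step 2**
Reactants: 2
Product: 3 (2-[3-bromo-4-(TBSO)phenyl]-4,4,5,5-tetramethyl-1,3,2-dioxaborolane)
Conditions: B2pin2 (1.1 equiv), Pd(dppf)Cl2 (3 mol%), KOAc, dioxane, 80 °C
Reagents that add atoms: B2pin2, CC1(C)OB(OC1(C)C)B1OC(C)(C)C(C)(C)O1
Why: Miyaura borylation is chemoselective for the C–I bond over the hindered ortho-OTBS C–Br bond.

**Step 3**
Reactants: 4 (3-bromo-4-hydroxybenzaldehyde)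
Product: 5 (3-bromo-4-(TBSO)benzaldehyde)
Conditions: TBSCl, imidazole, CH2Cl2/DMF, rt
Reagents that add atoms: TBSCl, CC(C)(C)[Si](C)(C)Cl
Why: The phenol is protected so it does not quench the enolate in step 5.

**Step 4**
Reactants: 6 (3,4-dibromo-2(5H)-furanone) and 3
Product: 7 (3-bromo-4-[3-bromo-4-(TBSO)phenyl]-2(5H)-furanone)
Conditions: Pd(PPh3)4 (5 mol%), 2 M aq. Na2CO3, DME, 50 °C; 1.05 equiv of 3
Reagents that add atoms: none
Why: Suzuki–Miyaura coupling occurs selectively at the more electrophilic β-C4–Br and leaves C3–Br for the NHK step. The vinyl bromide is far more reactive than the hindered aryl bromide on the boronate, so self-coupling is minimal.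

**Step 5**
Reactants: 7 and 5
Product: 8 ((Z)-3-bromo-4-[3-bromo-4-(TBSO)phenyl]-5-[3-bromo-4-(TBSO)benzylidene]furan-2(5H)-one)
Conditions: LiHMDS, THF, −78 °C; then 5, −78 °C; then Ac2O, DMAP, −78 → 0 °C; then DBU, CH2Cl2, 0 °C → rt
Reagents that add atoms: none (the acetate is lost in the elimination)
Why: A vinylogous aldol at C5 of the furanone dienolate is followed by acetylation and E1cB elimination, which gives the thermodynamically preferred Z-arylidene (aryl cis to the ring oxygen), as in rubrolide syntheses.

**Step 6 (key step)**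
Reactants: 8 and 9 (3,5-dibromo-4-methoxybenzaldehyde)
Product: 10 ((S)-carbinol, bis-TBS-protected target)
Conditions: CrCl2 (10 mol%), chiral sulfonamide ligand L* (12 mol%), NiCl2 (2 mol%), Mn (4 equiv), TMSCl, 2,6-lutidine, LiCl, THF/MeCN, 23 °C; then aq. citric acid workup
Reagents that add atoms: none (the transient O–TMS group is removed on workup)
Why: Proposed new method: Ni/Cr-mediated oxidative addition into the α-bromo-enoate C3–Br bond gives a vinylchromium(III) species, which adds to the aldehyde through a chiral Cr–sulfonamide complex that selects one enantiotopic face of the mirror-symmetric aldehyde, setting the (S)-carbinol. The closest known reactions are catalytic asymmetric Kishi-type NHK couplings of alkenyl halides and Ni/Cr couplings of 2-iodoenones with aldehydes. The aryl C–Br bonds, lactone and Z-alkene are expected to survive, and the hindered tetrasubstituted vinyl-Cr is the main risk.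

**Step 7**
Reactants: 10
Product: 11 (target)
Conditions: Et3N·3HF, THF, 0 °C → rt
Reagents that add atoms: none
Why: Buffered fluoride cleaves the labile bromophenol TBS ethers and leaves the aryl methyl ether, lactone, carbinol stereocentre and Z-alkene untouched.

**Compound list**

| No. | Name | SMILES | Role |
|---|---|---|---|
| 1 | 2-bromo-4-iodophenol | Oc1ccc(I)cc1Br | starting material |
| 2 | tert-butyl(2-bromo-4-iodophenoxy)dimethylsilane | CC(C)(C)[Si](C)(C)Oc1ccc(I)cc1Br | intermediate |
| 3 | aryl-Bpin, 2-[3-bromo-4-(TBSO)phenyl]-4,4,5,5-tetramethyl-1,3,2-dioxaborolane | CC(C)(C)[Si](C)(C)Oc1ccc(B2OC(C)(C)C(C)(C)O2)cc1Br | intermediate |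
| 4 | 3-bromo-4-hydroxybenzaldehyde | O=Cc1ccc(O)c(Br)c1 | starting material |
| 5 | 3-bromo-4-(TBSO)benzaldehyde | CC(C)(C)[Si](C)(C)Oc1ccc(C=O)cc1Br | intermediate |
| 6 | 3,4-dibromo-2(5H)-furanone | O=C1OCC(Br)=C1Br | starting material |
| 7 | 3-bromo-4-[3-bromo-4-(TBSO)phenyl]-2(5H)-furanone | O=C1OCC(c2ccc(O[Si](C)(C)C(C)(C)C)c(Br)c2)=C1Br | intermediate |
| 8 | (Z)-3-bromo-4-aryl-5-arylidene butenolide (bis-TBS) | BrC2=C(c3ccc(O[Si](C)(C)C(C)(C)C)c(Br)c3)/C(=C/c3ccc(O[Si](C)(C)C(C)(C)C)c(Br)c3)OC2=O | intermediate |
| 9 | 3,5-dibromo-4-methoxybenzaldehyde | COc1c(Br)cc(C=O)cc1Br | starting material |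
| 10 | (S)-carbinol, bis-TBS-protected target | COc1c(Br)cc([C@H](O)C2=C(c3ccc(O[Si](C)(C)C(C)(C)C)c(Br)c3)/C(=C/c3ccc(O[Si](C)(C)C(C)(C)C)c(Br)c3)OC2=O)cc1Br | intermediate |
| 11 | target | COc1c(Br)cc([C@H](O)C2=C(c3ccc(O)c(Br)c3)/C(=C/c3ccc(O)c(Br)c3)OC2=O)cc1Br | target |

**Step count**
- Total steps: 7.
- Longest linear sequence: 6 (steps 1, 2, 4, 5, 6, 7).

**Three steps most likely to fail**
1. **Step 6 (asymmetric NHK).** The hindered vinyl-Cr may give low conversion or low ee, or erode the Z-alkene.
   - Fallback: run a racemic NHK (no ligand) on 8, oxidise the carbinol with DMP to the 3-aroyl butenolide, then do an enantioselective CBS reduction with the catalyst enantiomer that gives (S). The stereocentre is then set by ketone reduction instead of C–C bond formation.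
2. **Step 4 (Suzuki).** C3/C4 selectivity may be poor, the aryl bromide may self-couple, or the TBS aryl ether may be labile in aqueous base.
   - Fallback: skip the Suzuki coupling. Take 3-bromo-4-(TBSO)acetophenone, α-acetoxylate it, then do a Horner–Wadsworth–Emmons reaction and lactonisation to give the 4-aryl-2(5H)-furanone, and install the 3-bromo group with Br2 then Et3N.
3. **Step 5 (aldol–dehydration).** The C3-bromo dienolate may react poorly, or Z/E selectivity may be low.
   - Fallback: prepare 3-(3-bromo-4-TBSO-phenyl)propiolic acid (Sonogashira of 2 with propiolic acid) and treat it with IBr. The trans haloiodination puts iodine cis to the acid. Sonogashira coupling at C–I with the TBS-protected 3-bromo-4-hydroxyphenylacetylene, then Ag2CO3 5-exo-dig lactonisation, gives 8 with Z-selectivity by construction.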